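**Retrosynthetic overview**

1. Numbering used throughout: cyclopentane C1–C2–C3(OH)–C4(Me2)–C5(OH); cycloheptanone C5–C6–C7–C8(Me)–C9(Me)–C10(=O)–C1; side chain C11–C12 on the butenolide C13(=C14–C15(=O)–O–C16). The target is traced back through desilylation and oxidation to a C10 carbinol.
2. Key disconnection C9–C11: Ti(III) opens a C9,C10-epoxide of the seven-membered ring to the tertiary C9 radical, which adds to the terminal carbon of 4-vinylfuran-2(5H)-one. The feature used is that the quaternary ring carbon C9 is bonded directly to the carbonyl carbon C10 (so the epoxide puts the radical on C9 and the oxygen on C10), and that C11 is the δ-carbon of the butenolide dienoate C11=C12–C13=C14–C15=O.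
3. The epoxide comes from hydroxyl-directed epoxidation of a C9=C10 cycloheptene, itself made by ring-closing metathesis on a trans-1-vinyl-2-alkenylcyclopentanol.
4. Cyclopentane stereocentres: CBS reduction of 2,2-dimethylcyclopentane-1,3-dione gives a temporary C5 carbinol that steers trans vinyl addition (C1) and anti reduction (C3). It is then oxidised, and C5 is rebuilt by Grignard addition of the C6–C9 chain (C8 from CBS reduction and Johnson–Claisen chirality transfer).
5. Ring order: five-membered ring (bought as the dione), then seven-membered ring (RCM); the butenolide ring is brought in intact in the key step.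

Key step: step 16

Remark: (E)-3-methylpent-3-en-2-one, 4-bromofuran-2(5H)-one and 2,2-dimethylcyclopentane-1,3-dione are taken as commercial; where a name and a SMILES string should differ in a descriptor, the SMILES string is meant.

**Route**

Step 1
Reactants: 1 (E)-3-methylpent-3-en-2-one
Product: 2 (2R,3E)-3-methylpent-3-en-2-ol
Conditions: (S)-Me-CBS (10 mol %), catecholborane, toluene, −78 °C; aq. NaOH
Reagents that add atoms: none
Why: Corey–Bakshi–Shibata reduction, in which the oxazaborolidine places the larger alkenyl group away from the catalyst and delivers hydride to one carbonyl face (1,2-reduction only), should give the (R)-carbinol that later relays its chirality to C8.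

Step 2
Reactants: 2 (2R,3E)-3-methylpent-3-en-2-ol
Product: 3 ethyl (3R,4E)-3,4-dimethylhex-4-enoate
Conditions: CH3C(OEt)3, EtCO2H (cat.), 140 °C, EtOH distilled off
Reagents that add atoms: triethyl orthoacetate, CC(OCC)(OCC)OCC
Why: Johnson–Claisen rearrangement through a chair transition state with the carbinol methyl equatorial transfers the C–O stereocentre suprafacially to the new C–C stereocentre (future C8, R) and forms the new trisubstituted alkene as the E isomer.

Step 3
Reactants: 3 ethyl (3R,4E)-3,4-dimethylhex-4-enoate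
Product: 4 (3R,4E)-3,4-dimethylhex-4-en-1-ol
Conditions: LiAlH4, Et2O, 0 °C
Reagents that add atoms: none
Why: Hydride reduction of the ester to the primary alcohol leaves the isolated trisubstituted alkene and the β-stereocentre untouched.

Step 4
Reactants: 4 (3R,4E)-3,4-dimethylhex-4-en-1-ol
Product: 5 (2E,4R)-6-bromo-3,4-dimethylhex-2-ene
Conditions: CBr4, PPh3, CH2Cl2, 0 °C
Reagents that add atoms: carbon tetrabromide, BrC(Br)(Br)Br
Why: Appel bromination converts the primary alcohol to the bromide under neutral conditions that do not touch the alkene or the stereocentre.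

Step 5
Reactants: 6 4-bromofuran-2(5H)-one
Product: 7 4-ethenylfuran-2(5H)-one
Conditions: tributyl(vinyl)stannane, Pd(PPh3)4 (5 mol %), BHT, toluene, 90 °C
Reagents that add atoms: tributyl(vinyl)stannane, C=C[Sn](CCCC)(CCCC)CCCC
Why: Stille coupling of the β-bromobutenolide (a vinylogous acyl bromide that undergoes oxidative addition readily) runs under neutral conditions that the base-sensitive lactone tolerates.

Step 6
Reactants: 8 2,2-dimethylcyclopentane-1,3-dione
Product: 9 (R)-3-hydroxy-2,2-dimethylcyclopentan-1-one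
Conditions: (S)-Me-CBS (20 mol %), BH3·SMe2 (0.6 equiv), THF, −30 °C
Reagents that add atoms: none
Why: Corey–Bakshi–Shibata monoreduction, with the quaternary carbon acting as the large substituent, should reduce one carbonyl enantioselectively to the (R)-carbinol, and substoichiometric borane limits over-reduction.

Step 7
Reactants: 9 (R)-3-hydroxy-2,2-dimethylcyclopentan-1-one
Product: 10 (R)-2,2-dimethyl-3-[(triethylsilyl)oxy]cyclopentan-1-one
Conditions: TESCl, imidazole, CH2Cl2, 0 °C to rt
Reagents that add atoms: chlorotriethylsilane, CC[Si](Cl)(CC)CC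
Why: Silyl ether formation gives a group bulky enough to steer the later conjugate addition and labile enough to be removed by dilute acid.

Step 8
Reactants: 10 (R)-2,2-dimethyl-3-[(triethylsilyl)oxy]cyclopentan-1-one
Product: 12 (4R)-5,5-dimethyl-4-[(triethylsilyl)oxy]cyclopent-2-en-1-one, via trimethylsilyl enol ether 11 (not isolated)
Conditions: LDA, THF, −78 °C, then TMSCl; then Pd(OAc)2 (10 mol %), O2, DMSO, rt
Reagents that add atoms: none
Why: Saegusa–Ito dehydrogenation gives a single regioisomer because the ketone can enolise only toward its CH2 group, the other α-carbon being quaternary.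

Step 9
Reactants: 12 (4R)-5,5-dimethyl-4-[(triethylsilyl)oxy]cyclopent-2-en-1-one
Product: 14 (3R,4R)-4-ethenyl-3-hydroxy-2,2-dimethylcyclopentan-1-one, via triethylsilyl-protected conjugate adduct 13 (not isolated)
Conditions: vinylMgBr, CuI (10 mol %), THF, −78 to −40 °C; then 1 M HCl, THF, rt
Reagents that add atoms: vinylmagnesium bromide, C=C[Mg]Br
Why: Copper-catalysed conjugate addition of the Grignard reagent occurs anti to the adjacent silyloxy group (as with 4-silyloxycyclopentenones), setting C1 trans to the temporary C5–O bond; the quaternary carbon prevents enolate equilibration and β-elimination, and the acidic work-up cleaves the triethylsilyl ether.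

Step 10
Reactants: 14 (3R,4R)-4-ethenyl-3-hydroxy-2,2-dimethylcyclopentan-1-one
Product: 15 (1R,3R,4R)-4-ethenyl-2,2-dimethylcyclopentane-1,3-diol
Conditions: Me4NBH(OAc)3, MeCN–AcOH, −25 °C
Reagents that add atoms: none
Why: Hydroxyl-directed (Evans–Saksena) reduction delivers hydride intramolecularly from the alkoxyborohydride on the C5 oxygen, so the new C3 hydroxyl should be anti to the C5 hydroxyl and therefore cis to the vinyl group, as the target requires.

Step 11
Reactants: 15 (1R,3R,4R)-4-ethenyl-2,2-dimethylcyclopentane-1,3-diol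
Product: 16 (1R,3R,5R)-3-{[tert-butyl(dimethyl)silyl]oxy}-5-ethenyl-2,2-dimethylcyclopentan-1-ol
Conditions: TBSCl (1.05 equiv), imidazole, DMF, −20 to 0 °C
Reagents that add atoms: tert-butyl(chloro)dimethylsilane, CC(C)(C)[Si](C)(C)Cl
Why: Site-selective silylation should favour the C3 hydroxyl, which is flanked by a CH2 group, over the C5 hydroxyl, which sits between the quaternary carbon and the vinyl-bearing methine.

Step 12
Reactants: 16 (1R,3R,5R)-3-{[tert-butyl(dimethyl)silyl]oxy}-5-ethenyl-2,2-dimethylcyclopentan-1-ol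
Product: 17 (2R,4R)-4-{[tert-butyl(dimethyl)silyl]oxy}-2-ethenyl-5,5-dimethylcyclopentan-1-one
Conditions: Dess–Martin periodinane, NaHCO3, CH2Cl2, 0 °C
Reagents that add atoms: none
Why: Dess–Martin oxidation under buffered, non-basic conditions should give the α-vinyl ketone without epimerisation or conjugation, and it erases the temporary C5 stereocentre after that centre has set C1 and C3.

Step 13
Reactants: 17 (2R,4R)-4-{[tert-butyl(dimethyl)silyl]oxy}-2-ethenyl-5,5-dimethylcyclopentan-1-one; 5 (2E,4R)-6-bromo-3,4-dimethylhex-2-ene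
Product: 19 (1S,3R,5R)-3-{[tert-butyl(dimethyl)silyl]oxy}-1-[(3R,4E)-3,4-dimethylhex-4-en-1-yl]-5-ethenyl-2,2-dimethylcyclopentan-1-ol, via Grignard reagent 18 (not isolated)
Conditions: 5, Mg, THF, rt; LaCl3·2LiCl, THF, 0 °C; 17, −78 to 0 °C; aq. NH4Cl
Reagents that add atoms: none
Why: Grignard 1,2-addition promoted by LaCl3·2LiCl (which suppresses enolisation of the α-vinyl ketone) should occur on the face opposite both the α-vinyl and the silyloxy groups, giving the C5 alcohol with OH cis to the vinyl group, which is the trans ring-fusion relationship.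

Step 14
Reactants: 19 (1S,3R,5R)-3-{[tert-butyl(dimethyl)silyl]oxy}-1-[(3R,4E)-3,4-dimethylhex-4-en-1-yl]-5-ethenyl-2,2-dimethylcyclopentan-1-ol
Product: 20 (2R,3aS,6R,8aR)-2-{[tert-butyl(dimethyl)silyl]oxy}-3,3,6,7-tetramethyl-2,3,4,5,6,8a-hexahydroazulen-3a(1H)-ol
Conditions: Hoveyda–Grubbs II (10 mol %), toluene (5 mM), 80 °C
Reagents that add atoms: none
Why: Ring-closing metathesis, initiated at the vinyl group and closing onto the trisubstituted alkene with loss of propene, forms the seven-membered ring as the C9=C10 cycloheptene; trans-1,2 tethers on a cyclopentane can span a seven-membered ring without undue strain.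

Step 15
Reactants: 20 (2R,3aS,6R,8aR)-2-{[tert-butyl(dimethyl)silyl]oxy}-3,3,6,7-tetramethyl-2,3,4,5,6,8a-hexahydroazulen-3a(1H)-ol
Product: 21 (2R,3aS,6R,7R,8S,8aR)-2-{[tert-butyl(dimethyl)silyl]oxy}-7,8-epoxy-3,3,6,7-tetramethyldecahydroazulen-3a-ol
Conditions: VO(acac)2 (5 mol %), t-BuOOH, CH2Cl2, 0 °C to rt
Reagents that add atoms: tert-butyl hydroperoxide, CC(C)(C)OO
Why: Vanadium-catalysed hydroxyl-directed epoxidation, in which the homoallylic C5 alkoxide binds vanadium and delivers the peroxide oxygen to the alkene face syn to itself, should place the C10–O bond on the same face as the C8 methyl group.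

Step 16
Reactants: 21 (2R,3aS,6R,7R,8S,8aR)-2-{[tert-butyl(dimethyl)silyl]oxy}-7,8-epoxy-3,3,6,7-tetramethyldecahydroazulen-3a-ol; 7 4-ethenylfuran-2(5H)-one
Product: 22 4-{2-[(2R,3aS,6R,7S,8S,8aR)-2-{[tert-butyl(dimethyl)silyl]oxy}-3a,8-dihydroxy-3,3,6,7-tetramethyldecahydroazulen-7-yl]ethyl}furan-2(5H)-one
Conditions: Cp2TiCl2 (2.5 equiv), Zn, THF, rt, added slowly to 21 and 7 (4 equiv), THF, rt; 1 M HCl
Reagents that add atoms: none
Why: This is a Nugent–RajanBabu-type reductive epoxide opening followed by radical conjugate (Giese) addition: Cp2TiCl transfers one electron to the Ti-bound epoxide, the C9–O bond breaks because it gives the tertiary radical, this nucleophilic C9 radical adds to the unsubstituted terminal carbon C11 of 7, and a second Cp2TiCl reduces the resulting dienyl radical to a titanium dienolate that is protonated on work-up to the conjugated butenolide. The closest known reaction types are titanocene(III)-mediated epoxide–acrylate couplings that build quaternary carbons from substituted epoxides, and the 1,6-addition of tertiary alkyl radicals to 4-vinylbutenolides. No ring is closed. The new quaternary stereocentre C9 is set by the substrate: the bulky C10–O–Ti group and the pseudoaxial C8 methyl lie on the same face of the planar radical, so C11 should enter from the opposite face, giving the C9 methyl cis to the C8 methyl, while C10 keeps the configuration of the epoxide. The step needs regioselective C–O cleavage (tertiary over secondary radical), 1,6- over 1,4-addition (terminal CH2 versus the disubstituted β-carbon of the lactone) and C–C bond formation faster than trapping of the radical by Ti(III), which the hindered tertiary radical, the excess of 7 and slow addition of the Ti(III) solution should secure. The lactone carbonyl is not reduced by Cp2TiCl, and the free C5 alcohol and the silyl ether are tolerated.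

Step 17
Reactants: 22 4-{2-[(2R,3aS,6R,7S,8S,8aR)-2-{[tert-butyl(dimethyl)silyl]oxy}-3a,8-dihydroxy-3,3,6,7-tetramethyldecahydroazulen-7-yl]ethyl}furan-2(5H)-one
Product: 23 4-{2-[(2R,3aS,6R,7S,8aS)-2-{[tert-butyl(dimethyl)silyl]oxy}-3a-hydroxy-3,3,6,7-tetramethyl-8-oxodecahydroazulen-7-yl]ethyl}furan-2(5H)-one
Conditions: Dess–Martin periodinane, NaHCO3, CH2Cl2, rt
Reagents that add atoms: none
Why: Dess–Martin oxidation converts the only secondary alcohol (C10) to the ketone, while the tertiary C5 alcohol, the silyl ether and the butenolide are inert and the buffered medium avoids retro-aldol cleavage or dehydration of the new β-hydroxy ketone.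

Step 18
Reactants: 23 4-{2-[(2R,3aS,6R,7S,8aS)-2-{[tert-butyl(dimethyl)silyl]oxy}-3a-hydroxy-3,3,6,7-tetramethyl-8-oxodecahydroazulen-7-yl]ethyl}furan-2(5H)-one
Product: 24 4-{2-[(2R,3aS,6R,7S,8aS)-2,3a-dihydroxy-3,3,6,7-tetramethyl-8-oxodecahydroazulen-7-yl]ethyl}furan-2(5H)-one (CNP0077405.1)
Conditions: HF·pyridine, THF, 0 °C to rt
Reagents that add atoms: none
Why: Desilylation with HF·pyridine is chosen over basic TBAF so that the β-hydroxy ketone does not undergo retro-aldol cleavage and the butenolide is not deprotonated.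

**Compound list**

1 | (E)-3-methylpent-3-en-2-one | CC(=O)/C(C)=C/C | starting material
2 | (2R,3E)-3-methylpent-3-en-2-ol | C[C@@H](O)/C(C)=C/C | intermediate
3 | ethyl (3R,4E)-3,4-dimethylhex-4-enoate | CCOC(=O)C[C@@H](C)/C(C)=C/C | intermediate
4 | (3R,4E)-3,4-dimethylhex-4-en-1-ol | OCC[C@@H](C)/C(C)=C/C | intermediate
5 | (2E,4R)-6-bromo-3,4-dimethylhex-2-ene | BrCC[C@@H](C)/C(C)=C/C | intermediate
6 | 4-bromofuran-2(5H)-one | BrC1=CC(=O)OC1 | starting material
7 | 4-ethenylfuran-2(5H)-one | C=CC1=CC(=O)OC1 | intermediate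
8 | 2,2-dimethylcyclopentane-1,3-dione | CC1(C)C(=O)CCC1=O | starting material
9 | (R)-3-hydroxy-2,2-dimethylcyclopentan-1-one | O=C1CC[C@@H](O)C1(C)C | intermediate
10 | (R)-2,2-dimethyl-3-[(triethylsilyl)oxy]cyclopentan-1-one | O=C1CC[C@@H](O[Si](CC)(CC)CC)C1(C)C | intermediate
11 | triethyl{[(1R)-2,2-dimethyl-3-(trimethylsilyloxy)cyclopent-3-en-1-yl]oxy}silane (trimethylsilyl enol ether of 10) | C[Si](C)(C)OC1=CC[C@@H](O[Si](CC)(CC)CC)C1(C)C | intermediate
12 | (4R)-5,5-dimethyl-4-[(triethylsilyl)oxy]cyclopent-2-en-1-one | O=C1C=C[C@@H](O[Si](CC)(CC)CC)C1(C)C | intermediate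
13 | (3R,4R)-4-ethenyl-2,2-dimethyl-3-[(triethylsilyl)oxy]cyclopentan-1-one | O=C1C[C@H](C=C)[C@@H](O[Si](CC)(CC)CC)C1(C)C | intermediate
14 | (3R,4R)-4-ethenyl-3-hydroxy-2,2-dimethylcyclopentan-1-one | O=C1C[C@H](C=C)[C@@H](O)C1(C)C | intermediate
15 | (1R,3R,4R)-4-ethenyl-2,2-dimethylcyclopentane-1,3-diol | O[C@@H]1C[C@H](C=C)[C@@H](O)C1(C)C | intermediate
16 | (1R,3R,5R)-3-{[tert-butyl(dimethyl)silyl]oxy}-5-ethenyl-2,2-dimethylcyclopentan-1-ol | CC(C)(C)[Si](C)(C)O[C@@H]1C[C@H](C=C)[C@@H](O)C1(C)C | intermediate
17 | (2R,4R)-4-{[tert-butyl(dimethyl)silyl]oxy}-2-ethenyl-5,5-dimethylcyclopentan-1-one | CC(C)(C)[Si](C)(C)O[C@@H]1C[C@H](C=C)C(=O)C1(C)C | intermediate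
18 | [(3R,4E)-3,4-dimethylhex-4-en-1-yl]magnesium bromide | Br[Mg]CC[C@@H](C)/C(C)=C/C | intermediate
19 | (1S,3R,5R)-3-{[tert-butyl(dimethyl)silyl]oxy}-1-[(3R,4E)-3,4-dimethylhex-4-en-1-yl]-5-ethenyl-2,2-dimethylcyclopentan-1-ol | CC(C)(C)[Si](C)(C)O[C@@H]1C[C@H](C=C)[C@@](O)(CC[C@@H](C)/C(C)=C/C)C1(C)C | intermediate
20 | (2R,3aS,6R,8aR)-2-{[tert-butyl(dimethyl)silyl]oxy}-3,3,6,7-tetramethyl-2,3,4,5,6,8a-hexahydroazulen-3a(1H)-ol | CC(C)(C)[Si](C)(C)O[C@@H]1C[C@@H]2C=C(C)[C@H](C)CC[C@@]2(O)C1(C)C | intermediate
21 | (2R,3aS,6R,7R,8S,8aR)-2-{[tert-butyl(dimethyl)silyl]oxy}-7,8-epoxy-3,3,6,7-tetramethyldecahydroazulen-3a-ol | CC(C)(C)[Si](C)(C)O[C@@H]1C[C@@H]2[C@@H]3O[C@]3(C)[C@H](C)CC[C@@]2(O)C1(C)C | intermediate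
22 | 4-{2-[(2R,3aS,6R,7S,8S,8aR)-2-{[tert-butyl(dimethyl)silyl]oxy}-3a,8-dihydroxy-3,3,6,7-tetramethyldecahydroazulen-7-yl]ethyl}furan-2(5H)-one | CC(C)(C)[Si](C)(C)O[C@@H]1C[C@@H]2[C@H](O)[C@@](C)(CCC3=CC(=O)OC3)[C@H](C)CC[C@@]2(O)C1(C)C | intermediate
23 | 4-{2-[(2R,3aS,6R,7S,8aS)-2-{[tert-butyl(dimethyl)silyl]oxy}-3a-hydroxy-3,3,6,7-tetramethyl-8-oxodecahydroazulen-7-yl]ethyl}furan-2(5H)-one | CC(C)(C)[Si](C)(C)O[C@@H]1C[C@@H]2C(=O)[C@@](C)(CCC3=CC(=O)OC3)[C@H](C)CC[C@@]2(O)C1(C)C | intermediate
24 | 4-{2-[(2R,3aS,6R,7S,8aS)-2,3a-dihydroxy-3,3,6,7-tetramethyl-8-oxodecahydroazulen-7-yl]ethyl}furan-2(5H)-one (CNP0077405.1) | C[C@@H]1CC[C@]2(O)[C@H](C[C@@H](O)C2(C)C)C(=O)[C@@]1(C)CCC1=CC(=O)OC1 | target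

**Totals and risks**

Total step count: 18. Longest linear sequence: 13 steps (steps 6–18, from 2,2-dimethylcyclopentane-1,3-dione).

Steps most likely to fail:

Step 16. The tertiary radical may be trapped by Ti(III) before it adds (β-hydride elimination to an allylic alcohol or deoxygenation back to the alkene), the acceptor may oligomerise, or facial selectivity at C9 may erode. The fallback sets out from 21 and comes back at 22. MgBr2·OEt2 in Et2O at −20 °C should open the epoxide at its tertiary carbon to give tertiary bromohydrin F1. Bromine-atom abstraction from it with (Me3Si)3SiH and AIBN in toluene at 80 °C, in the presence of an excess of 7, generates the same C9 radical without titanium (tin-free Giese addition), so radical generation no longer competes with Ti(III) trapping.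

Step 15. Facial selectivity may be poor, because the pseudoaxial C8 methyl hinders the face to which the tertiary homoallylic hydroxyl must deliver the oxidant, and undirected attack would give the other epoxide. The fallback sets out from 20 and comes back at 21. TMSOTf and 2,6-lutidine cap the C5 hydroxyl as trimethylsilyl ether F2, so that it cannot capture the bromonium ion. NBS in aqueous THF then adds bromine from the less hindered face and water at C9 to give bromohydrin F3. K2CO3 in MeOH closes the epoxide by SN2 displacement at C10 and removes the trimethylsilyl group, so the oxygen ends on the face opposite to the first electrophilic attack, which is the face direct epoxidation would avoid.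

Step 11. Site selectivity between the two hindered secondary hydroxyls may be poor (silylation at C5 or at both). The fallback sets out from 14, replaces steps 10 and 11, and comes back at 16. A samarium-catalysed Evans–Tishchenko reduction (SmI2 cat., PhCHO, THF, −10 °C) reduces the ketone anti to the hydroxyl and leaves the acyl group on the directing C5 oxygen, giving monobenzoate F4 with the two oxygens differentiated by mechanism. TBSOTf and 2,6-lutidine then silylate the free C3 hydroxyl to give silyl ether benzoate F5, and K2CO3 in MeOH removes the benzoate.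

**Further compounds**

F1 | step 16 | (2R,3aS,6R,7S,8S,8aR)-7-bromo-2-{[tert-butyl(dimethyl)silyl]oxy}-3,3,6,7-tetramethyldecahydroazulene-3a,8-diol (tertiary bromohydrin from 21) | CC(C)(C)[Si](C)(C)O[C@@H]1C[C@@H]2[C@H](O)[C@@](C)(Br)[C@H](C)CC[C@@]2(O)C1(C)C
F2 | step 15 | trimethylsilyl ether of 20 at the C5 (3a) oxygen | CC(C)(C)[Si](C)(C)O[C@@H]1C[C@@H]2C=C(C)[C@H](C)CC[C@@]2(O[Si](C)(C)C)C1(C)C
F3 | step 15 | bromohydrin of F2 with bromine at C10 and hydroxyl at C9, trans | CC(C)(C)[Si](C)(C)O[C@@H]1C[C@@H]2[C@@H](Br)[C@](C)(O)[C@H](C)CC[C@@]2(O[Si](C)(C)C)C1(C)C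
F4 | step 11 | (1R,3R,5R)-5-ethenyl-3-hydroxy-2,2-dimethylcyclopentyl benzoate | O[C@@H]1C[C@H](C=C)[C@@H](OC(=O)c2ccccc2)C1(C)C
F5 | step 11 | (1R,3R,5R)-3-{[tert-butyl(dimethyl)silyl]oxy}-5-ethenyl-2,2-dimethylcyclopentyl benzoate | CC(C)(C)[Si](C)(C)O[C@@H]1C[C@H](C=C)[C@@H](OC(=O)c2ccccc2)C1(C)C
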